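The O7–prenyl bond is cut first. The 4-oxo/3-hydroxy pair is then traced back to a C3=C4 alkene, that alkene is opened by retro-metathesis, and O1–C2 is cut last. This leaves a ring A vinylphenol and a ring B cinnamyl carbonate.
Enabling feature: in ring C only C2 (bound to O1 and the ring B aryl) cannot come from an alkene. C3 and C4 each carry one oxygen, so both derive from a C3=C4 double bond held between C2 and C4a, which is a 2H-chromene.
Forward order: rings A and B are bought and joined at O1–C2 (step 7). Ring C closes at C3=C4 (step 8), C3 and C4 are oxygenated (steps 9 and 10), and the prenyl chain goes on O7 (step 12).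
Stereochemistry: C2 comes from the chiral iridium catalyst. C3 comes from substrate control, because OsO4 adds to the alkene face away from the C2 aryl group. The C4 carbinol centre is erased on oxidation.
Protecting groups: the ring A MOM ethers are removed by acid before the acid-labile prenyl ether exists, and the 5-OH···O=C4 hydrogen bond then steers alkylation to O7. The ring B TIPS ethers leave last with buffered fluoride.

Key step: step 8

Remark on descriptors: C2 keeps one spatial arrangement from step 7 to the target. It is S in the metathesis precursor and in the flav-3-ene, where the aryl carbon outranks the alkene carbon. It becomes R once C3 bears oxygen and outranks the aryl carbon.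
Assumption: the (Sa,S,S) ligand is taken to give the S ether, by analogy with phenoxide additions to cinnamyl carbonates under the same catalyst. If the sense proves opposite, the equally available mirror-image ligand is used and nothing else changes.

Step 1
Reactants: 1 3,4-dihydroxybenzaldehyde; 2 triisopropylsilyl chloride
Product: 3 3,4-bis(triisopropylsilyloxy)benzaldehyde
Conditions: TIPSCl (2.3 equiv), imidazole (5 equiv), DMF, rt
Reagents that add atoms: triisopropylsilyl chloride 2, CC(C)[Si](Cl)(C(C)C)C(C)C
Why: Imidazole-promoted silylation of phenols caps both catechol oxygens with groups that resist base, dilute acid, OsO4 and MnO2 yet leave with fluoride at the end.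

Step 2
Reactants: 3 3,4-bis(triisopropylsilyloxy)benzaldehyde; 4 ethyl (triphenylphosphoranylidene)acetate
Product: 5 ethyl (E)-3-[3,4-bis(triisopropylsilyloxy)phenyl]prop-2-enoate
Conditions: Ph3P=CHCO2Et (1.2 equiv), CH2Cl2, rt to 40 °C
Reagents that add atoms: ethyl (triphenylphosphoranylidene)acetate 4, CCOC(=O)C=P(c1ccccc1)(c1ccccc1)c1ccccc1
Why: Wittig olefination with a stabilised ylide should give the E cinnamate under neutral conditions that leave aryl silyl ethers alone.

Step 3
Reactants: 5 ethyl (E)-3-[3,4-bis(triisopropylsilyloxy)phenyl]prop-2-enoate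
Product: 6 (E)-3-[3,4-bis(triisopropylsilyloxy)phenyl]prop-2-en-1-ol
Conditions: i-Bu2AlH (2.3 equiv), CH2Cl2, −78 °C; aq. potassium sodium tartrate
Reagents that add atoms: none
Why: 1,2-Reduction of a conjugated ester with i-Bu2AlH should stop at the allylic alcohol and touch neither the alkene nor the silyl ethers.

Step 4
Reactants: 6 (E)-3-[3,4-bis(triisopropylsilyloxy)phenyl]prop-2-en-1-ol; 7 methyl chloroformate
Product: 8 (E)-3-[3,4-bis(triisopropylsilyloxy)phenyl]prop-2-en-1-yl methyl carbonate
Conditions: ClCO2Me (1.5 equiv), pyridine (3 equiv), CH2Cl2, 0 °C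
Reagents that add atoms: methyl chloroformate 7, COC(=O)Cl
Why: O-Acylation of the primary allylic alcohol gives the linear carbonate, the usual leaving group for iridium-catalysed allylic substitution because it ionises with loss of CO2 and supplies its own base.

Step 5
Reactants: 9 2,4,6-trihydroxybenzaldehyde; 10 chloromethyl methyl ether
Product: 11 2-hydroxy-4,6-bis(methoxymethoxy)benzaldehyde
Conditions: MOMCl (2.1 equiv), i-Pr2NEt (2.5 equiv), CH2Cl2, 0 °C to rt
Reagents that add atoms: chloromethyl methyl ether 10, COCCl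
Why: In this MOM protection by O-alkylation, two equivalents take the 4-OH and one of the two equivalent ortho hydroxyls, and the last hydroxyl stays free because it is locked in a hydrogen bond to the formyl oxygen.

Step 6
Reactants: 11 2-hydroxy-4,6-bis(methoxymethoxy)benzaldehyde; 12 methyltriphenylphosphonium bromide
Product: 13 3,5-bis(methoxymethoxy)-2-vinylphenol
Conditions: MePPh3Br (2.5 equiv), KOt-Bu (2.5 equiv), THF, 0 °C to rt; aq. NH4Cl; filtered through Et3N-deactivated silica and used at once
Reagents that add atoms: methyltriphenylphosphonium bromide 12, C[P+](c1ccccc1)(c1ccccc1)c1ccccc1.[Br-]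
Why: In this Wittig methylenation of a salicylaldehyde, the first equivalent of ylide only deprotonates the phenol and the unstabilised ylide is reactive enough to olefinate the resulting phenoxide aldehyde.

Step 7
Reactants: 13 3,5-bis(methoxymethoxy)-2-vinylphenol; 8 (E)-3-[3,4-bis(triisopropylsilyloxy)phenyl]prop-2-en-1-yl methyl carbonate
Product: 14 (S)-1-[3,4-bis(triisopropylsilyloxy)phenyl]prop-2-en-1-yl 3,5-bis(methoxymethoxy)-2-vinylphenyl ether
Conditions: [Ir(cod)Cl]2 (2 mol %), (Sa,S,S)-(1,1'-binaphthalene-2,2'-diyl) N,N-bis(1-phenylethyl)phosphoramidite (4 mol %), pre-activated with n-PrNH2 (THF, 50 °C, volatiles removed); 13 (1.2 equiv), K3PO4 (1.0 equiv, proton shuttle), THF, rt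
Reagents that add atoms: none
Why: In this iridium-catalysed asymmetric allylic etherification, the cyclometalated iridium phosphoramidite ionises 8 to a π-allyl complex, the phenoxide of 13 attacks the aryl-bearing terminus opposite the metal to give the branched ether, and the ligand selects the bound allyl face and so sets C2 as S, the proton of 13 ending on the expelled methoxide.

Step 8
Reactants: 14 (S)-1-[3,4-bis(triisopropylsilyloxy)phenyl]prop-2-en-1-yl 3,5-bis(methoxymethoxy)-2-vinylphenyl ether
Product: 15 (2S)-5,7-bis(methoxymethoxy)-2-[3,4-bis(triisopropylsilyloxy)phenyl]-2H-chromene (protected flav-3-ene)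
Conditions: second-generation Grubbs catalyst RuCl2(=CHPh)(PCy3)(H2IMes) (5 mol %), 1,4-benzoquinone (10 mol %), CH2Cl2 (5 mM), 40 °C, argon, dark
Reagents that add atoms: none
Why: The catalyst benzylidene first exchanges with the more accessible monosubstituted allyl alkene of 14 and places ruthenium on C3; this alkylidene adds in a [2+2] sense to the ortho vinyl group, and cycloreversion of the ruthenacyclobutane releases 15 and a ruthenium methylidene that carries the chain while ethylene escapes. The closest known reaction type is ring-closing metathesis of 2-vinylaryl allyl ethers to 2H-chromenes, including 2-aryl members whose ethers come from iridium catalysis. Ring C closes as a six-membered ring in which both reacting carbons (C3 and C4) become endocyclic, the ortho O1–C8a–C4a arrangement holding the two alkenes within reach and the ring size enforcing the cis alkene. No stereocentre is created, and no bond at C2 is made or broken, so the configuration from step 7 is carried through. The selectivity required is chemoselectivity: closure must outrun dimerisation, which dilution and the favourable ring size secure, and it must outrun hydride-induced migration of the allyl double bond toward C2, which 1,4-benzoquinone suppresses. Neutral, aprotic, dark conditions keep the chromene from ionising at C2 or opening electrocyclically, and 15 is carried forward without storage.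

Step 9
Reactants: 15 (2S)-5,7-bis(methoxymethoxy)-2-[3,4-bis(triisopropylsilyloxy)phenyl]-2H-chromene
Product: 16 (2R,3S,4S)-5,7-bis(methoxymethoxy)-2-[3,4-bis(triisopropylsilyloxy)phenyl]chromane-3,4-diol (2,3-trans-3,4-cis)
Conditions: OsO4 (4 mol %), N-methylmorpholine N-oxide (1.5 equiv), acetone/THF/H2O, 0 °C to rt; aq. Na2SO3; Et3N-deactivated silica
Reagents that add atoms: OsO4 (catalytic oxygen carrier), O=[Os](=O)(=O)=O; N-methylmorpholine N-oxide, C[N+]1([O-])CCOCC1; water, O
Why: In this Upjohn dihydroxylation, OsO4 adds suprafacially in a [3+2] manner to the electron-rich cis alkene from the face opposite the C2 aryl group, so the two new hydroxyls are cis to each other and 3-OH is trans to the aryl group (3S,4S), as known for flav-3-enes.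

Step 10
Reactants: 16 (2R,3S,4S)-5,7-bis(methoxymethoxy)-2-[3,4-bis(triisopropylsilyloxy)phenyl]chromane-3,4-diol
Product: 17 (2R,3R)-3-hydroxy-5,7-bis(methoxymethoxy)-2-[3,4-bis(triisopropylsilyloxy)phenyl]chroman-4-one
Conditions: activated MnO2 (15 equiv), CH2Cl2, rt
Reagents that add atoms: none
Why: In this chemoselective benzylic oxidation with activated MnO2, a reaction type known for flavan-3,4-diols, only the C4 carbinol is activated by the oxygen-rich ring A, so the 3-OH stays, C4 loses its stereocentre, and C2 and C3 keep theirs in the thermodynamically preferred trans arrangement.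

Step 11
Reactants: 17 (2R,3R)-3-hydroxy-5,7-bis(methoxymethoxy)-2-[3,4-bis(triisopropylsilyloxy)phenyl]chroman-4-one
Product: 18 (2R,3R)-3,5,7-trihydroxy-2-[3,4-bis(triisopropylsilyloxy)phenyl]chroman-4-one
Conditions: conc. aq. HCl (to ca. 0.5 M), MeOH/THF (3:1), 40 °C
Reagents that add atoms: none
Why: In this acid-catalysed acetal exchange both aryl MOM groups pass to methanol (the 5-O-MOM assisted by the adjacent carbonyl), aryl TIPS ethers solvolyse far more slowly in dilute acid, and running it before step 12 spares the prenyl ether any contact with acid.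

Step 12
Reactants: 18 (2R,3R)-3,5,7-trihydroxy-2-[3,4-bis(triisopropylsilyloxy)phenyl]chroman-4-one; 19 1-bromo-3-methylbut-2-ene (prenyl bromide)
Product: 20 (2R,3R)-3,5-dihydroxy-7-(3-methylbut-2-en-1-yloxy)-2-[3,4-bis(triisopropylsilyloxy)phenyl]chroman-4-one
Conditions: prenyl bromide (1.1 equiv), K2CO3 (1.2 equiv), acetone, rt, argon
Reagents that add atoms: 1-bromo-3-methylbut-2-ene 19, CC(C)=CCBr
Why: In this Williamson ether synthesis under weak base, the 7-OH (para to the C4 carbonyl) is the most acidic site and the only one K2CO3 ionises, since the 5-OH is hydrogen-bonded to C4=O and the 3-OH is an ordinary alcohol, while the silylated 4'-oxygen closes the quinone methide path by which free dihydroflavonols epimerise at C2.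

Step 13
Reactants: 20 (2R,3R)-3,5-dihydroxy-7-(3-methylbut-2-en-1-yloxy)-2-[3,4-bis(triisopropylsilyloxy)phenyl]chroman-4-one
Product: 21 (2R,3R)-2-(3,4-dihydroxyphenyl)-3,5-dihydroxy-7-(3-methylbut-2-en-1-yloxy)chroman-4-one (7-O-prenyltaxifolin, CNP0296402.1)
Conditions: Bu4NF (2.2 equiv), AcOH (2.4 equiv), THF, 0 °C, argon
Reagents that add atoms: none
Why: This fluoride-driven cleavage of aryl silyl ethers is buffered with acetic acid, so the released catecholate is protonated at once and the prenyl ether, the ketol, C2 and C3 see neither acid nor base.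

Compound list
1 | 3,4-dihydroxybenzaldehyde | O=Cc1ccc(O)c(O)c1 | starting material
2 | triisopropylsilyl chloride | CC(C)[Si](Cl)(C(C)C)C(C)C | starting material
3 | 3,4-bis(triisopropylsilyloxy)benzaldehyde | O=Cc1ccc(O[Si](C(C)C)(C(C)C)C(C)C)c(O[Si](C(C)C)(C(C)C)C(C)C)c1 | intermediate
4 | ethyl (triphenylphosphoranylidene)acetate | CCOC(=O)C=P(c1ccccc1)(c1ccccc1)c1ccccc1 | starting material
5 | ethyl (E)-3-[3,4-bis(triisopropylsilyloxy)phenyl]prop-2-enoate | CCOC(=O)/C=C/c1ccc(O[Si](C(C)C)(C(C)C)C(C)C)c(O[Si](C(C)C)(C(C)C)C(C)C)c1 | intermediate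
6 | (E)-3-[3,4-bis(triisopropylsilyloxy)phenyl]prop-2-en-1-ol | OC/C=C/c1ccc(O[Si](C(C)C)(C(C)C)C(C)C)c(O[Si](C(C)C)(C(C)C)C(C)C)c1 | intermediate
7 | methyl chloroformate | COC(=O)Cl | starting material
8 | (E)-3-[3,4-bis(triisopropylsilyloxy)phenyl]prop-2-en-1-yl methyl carbonate | COC(=O)OC/C=C/c1ccc(O[Si](C(C)C)(C(C)C)C(C)C)c(O[Si](C(C)C)(C(C)C)C(C)C)c1 | intermediate
9 | 2,4,6-trihydroxybenzaldehyde | O=Cc1c(O)cc(O)cc1O | starting material
10 | chloromethyl methyl ether | COCCl | starting material
11 | 2-hydroxy-4,6-bis(methoxymethoxy)benzaldehyde | O=Cc1c(O)cc(OCOC)cc1OCOC | intermediate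
12 | methyltriphenylphosphonium bromide | C[P+](c1ccccc1)(c1ccccc1)c1ccccc1.[Br-] | starting material
13 | 3,5-bis(methoxymethoxy)-2-vinylphenol | C=Cc1c(O)cc(OCOC)cc1OCOC | intermediate
14 | (S)-1-[3,4-bis(triisopropylsilyloxy)phenyl]prop-2-en-1-yl 3,5-bis(methoxymethoxy)-2-vinylphenyl ether | COCOc1cc(OCOC)c(C=C)c(c1)O[C@@H](C=C)c1ccc(O[Si](C(C)C)(C(C)C)C(C)C)c(O[Si](C(C)C)(C(C)C)C(C)C)c1 | intermediate
15 | (2S)-5,7-bis(methoxymethoxy)-2-[3,4-bis(triisopropylsilyloxy)phenyl]-2H-chromene | COCOc1cc(OCOC)c2c(c1)O[C@H](c1ccc(O[Si](C(C)C)(C(C)C)C(C)C)c(O[Si](C(C)C)(C(C)C)C(C)C)c1)C=C2 | intermediate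
16 | (2R,3S,4S)-5,7-bis(methoxymethoxy)-2-[3,4-bis(triisopropylsilyloxy)phenyl]chromane-3,4-diol | COCOc1cc(OCOC)c2c(c1)O[C@H](c1ccc(O[Si](C(C)C)(C(C)C)C(C)C)c(O[Si](C(C)C)(C(C)C)C(C)C)c1)[C@@H](O)[C@H]2O | intermediate
17 | (2R,3R)-3-hydroxy-5,7-bis(methoxymethoxy)-2-[3,4-bis(triisopropylsilyloxy)phenyl]chroman-4-one | COCOc1cc(OCOC)c2c(c1)O[C@H](c1ccc(O[Si](C(C)C)(C(C)C)C(C)C)c(O[Si](C(C)C)(C(C)C)C(C)C)c1)[C@@H](O)C2=O | intermediate
18 | (2R,3R)-3,5,7-trihydroxy-2-[3,4-bis(triisopropylsilyloxy)phenyl]chroman-4-one | Oc1cc(O)c2c(c1)O[C@H](c1ccc(O[Si](C(C)C)(C(C)C)C(C)C)c(O[Si](C(C)C)(C(C)C)C(C)C)c1)[C@@H](O)C2=O | intermediate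
19 | 1-bromo-3-methylbut-2-ene (prenyl bromide) | CC(C)=CCBr | starting material
20 | (2R,3R)-3,5-dihydroxy-7-(3-methylbut-2-en-1-yloxy)-2-[3,4-bis(triisopropylsilyloxy)phenyl]chroman-4-one | CC(C)=CCOc1cc(O)c2c(c1)O[C@H](c1ccc(O[Si](C(C)C)(C(C)C)C(C)C)c(O[Si](C(C)C)(C(C)C)C(C)C)c1)[C@@H](O)C2=O | intermediate
21 | (2R,3R)-2-(3,4-dihydroxyphenyl)-3,5-dihydroxy-7-(3-methylbut-2-en-1-yloxy)chroman-4-one | CC(C)=CCOc1cc(O)c2c(c1)O[C@H](c1ccc(O)c(O)c1)[C@@H](O)C2=O | target

Total step count: 13
Longest linear sequence: 11 steps (steps 1 to 4, then 7 to 13). Steps 5 and 6 form the short ring A branch.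

Steps most likely to fail

Risk at step 7. The phenoxide may attack the unsubstituted allyl terminus, or the electron-rich ring A may be allylated at carbon. The product ether may also re-ionise on the catalyst, with loss of enantiopurity. The fallback makes O1–C2 by an invertive displacement and takes the stereocentre from an enzymatic resolution. It sets out from aldehyde 3. Vinylmagnesium bromide (THF, −78 °C) should give racemic 1-[3,4-bis(triisopropylsilyloxy)phenyl]prop-2-en-1-ol F1. Candida antarctica lipase B with vinyl acetate (methyl tert-butyl ether, rt) should acylate the R enantiomer preferentially, with aryl as the large group and vinyl as the medium group. This gives (R)-1-[3,4-bis(triisopropylsilyloxy)phenyl]prop-2-en-1-yl acetate F2, which is separated from the unreacted S alcohol. Brief methanolysis (K2CO3, MeOH, 0 °C) should free (R)-1-[3,4-bis(triisopropylsilyloxy)phenyl]prop-2-en-1-ol F3. A Mitsunobu coupling of this alcohol with phenol 13 (PPh3, diisopropyl azodicarboxylate, toluene, −20 °C) should proceed with inversion. It comes back to the route at 14.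

Risk at step 10. The ketol may be over-oxidised to the flavonol or to a 3,4-dione, or the cis glycol may be cleaved. The very labile C4 hydroxyl may also ionise on the oxide surface. The fallback tells the two hydroxyls apart by protection and does not rely on the oxidant. It sets out from diol 16. Et3SiCl and imidazole (CH2Cl2, −20 °C) should silylate the equatorial, less crowded 3-OH, because the 4-OH is pseudo-axial and pressed against the peri 5-O-MOM group. This gives (2R,3S,4S)-5,7-bis(methoxymethoxy)-3-(triethylsilyloxy)-2-[3,4-bis(triisopropylsilyloxy)phenyl]chroman-4-ol F4. Dess–Martin periodinane with NaHCO3 (CH2Cl2, 0 °C) should then give (2R,3R)-5,7-bis(methoxymethoxy)-3-(triethylsilyloxy)-2-[3,4-bis(triisopropylsilyloxy)phenyl]chroman-4-one F5. The acid treatment of step 11 removes the triethylsilyl group together with both MOM groups. The fallback therefore adds one operation and comes back to the route at 18.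

Risk at step 6. Olefination of the strongly deactivated phenoxide aldehyde may be sluggish, and the electron-rich ortho-hydroxystyrene may oligomerise under traces of acid during isolation. The fallback reverses the order of events so that no free vinylphenol is handled. It sets out from aldehyde 11 and carbonate 8. Under the catalyst of step 7 these should give (S)-2-({1-[3,4-bis(triisopropylsilyloxy)phenyl]prop-2-en-1-yl}oxy)-4,6-bis(methoxymethoxy)benzaldehyde F6. Its formyl group lowers the carbon nucleophilicity of ring A. The aldehyde is no longer conjugated to a phenoxide, and it is methylenated with Ph3P=CH2 (1.2 equiv, THF, 0 °C). This comes back to the route at 14.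

Further compounds
F1 | step 7 | racemic 1-[3,4-bis(triisopropylsilyloxy)phenyl]prop-2-en-1-ol | OC(C=C)c1ccc(O[Si](C(C)C)(C(C)C)C(C)C)c(O[Si](C(C)C)(C(C)C)C(C)C)c1
F2 | step 7 | (R)-1-[3,4-bis(triisopropylsilyloxy)phenyl]prop-2-en-1-yl acetate | CC(=O)O[C@H](C=C)c1ccc(O[Si](C(C)C)(C(C)C)C(C)C)c(O[Si](C(C)C)(C(C)C)C(C)C)c1
F3 | step 7 | (R)-1-[3,4-bis(triisopropylsilyloxy)phenyl]prop-2-en-1-ol | O[C@H](C=C)c1ccc(O[Si](C(C)C)(C(C)C)C(C)C)c(O[Si](C(C)C)(C(C)C)C(C)C)c1
F4 | step 10 | (2R,3S,4S)-5,7-bis(methoxymethoxy)-3-(triethylsilyloxy)-2-[3,4-bis(triisopropylsilyloxy)phenyl]chroman-4-ol | COCOc1cc(OCOC)c2c(c1)O[C@H](c1ccc(O[Si](C(C)C)(C(C)C)C(C)C)c(O[Si](C(C)C)(C(C)C)C(C)C)c1)[C@@H](O[Si](CC)(CC)CC)[C@H]2O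
F5 | step 10 | (2R,3R)-5,7-bis(methoxymethoxy)-3-(triethylsilyloxy)-2-[3,4-bis(triisopropylsilyloxy)phenyl]chroman-4-one | COCOc1cc(OCOC)c2c(c1)O[C@H](c1ccc(O[Si](C(C)C)(C(C)C)C(C)C)c(O[Si](C(C)C)(C(C)C)C(C)C)c1)[C@@H](O[Si](CC)(CC)CC)C2=O
F6 | step 6 | (S)-2-({1-[3,4-bis(triisopropylsilyloxy)phenyl]prop-2-en-1-yl}oxy)-4,6-bis(methoxymethoxy)benzaldehyde | COCOc1cc(OCOC)c(C=O)c(c1)O[C@@H](C=C)c1ccc(O[Si](C(C)C)(C(C)C)C(C)C)c(O[Si](C(C)C)(C(C)C)C(C)C)c1
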